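The plan disconnects O9–C12, C13–Br and C8–Br together. In the target both bromines sit beta and anti to O9, the oxygen of ring B (O9, C9–C12): C8–Br flanks C9–O9 and C13–Br flanks C12–O9. Formal addition of Br2 to an acyclic cis-8,9-epoxy-12E-alkene should therefore close ring B and fix C8, C12 and C13 in one operation, by way of a bromonium ion and a bicyclic epoxonium ion. The precursor is the linear C15 (3Z,12E)-diene-1,6-diyne with the cis-epoxide, a C10 silyl ether and a protective C1 trimethylsilyl cap. Ring A (O10–C7) is closed afterwards on the untouched C6–C7 alkyne.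

Key step: step 10

Remark: atoms carry the chain numbering C1 (terminal alkyne carbon) to C15; O9 joins C9 and C12 (ring B), O10 joins C7 and C10 (ring A); compound 1 is assumed to be available as the pure Z isomer.

Step 1
Reactants: 1 (Z)-pent-2-en-4-yn-1-ol; 2 chlorotrimethylsilane
Product: 4 (Z)-5-(trimethylsilyl)pent-2-en-4-yn-1-ol, via bis-silylated enynol 3 (not isolated)
Conditions: n-BuLi (2.1 equiv), THF, −78 °C; 2 (2.2 equiv), −78 °C to rt; then 1 M HCl, rt
Reagents that add atoms: chlorotrimethylsilane, C[Si](C)(C)Cl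
Why: Double deprotonation gives the alkoxide–acetylide, both sites are silylated (acetylide C-silylation), and dilute acid hydrolyses only the labile O–Si bond, so the Z-alkene is untouched and no stereocentre is formed.

Step 2
Reactants: 4 (Z)-5-(trimethylsilyl)pent-2-en-4-yn-1-ol
Product: 5 (Z)-(5-bromopent-3-en-1-yn-1-yl)trimethylsilane
Conditions: CBr4, PPh3, CH2Cl2, −20 to 0 °C
Reagents that add atoms: tetrabromomethane, BrC(Br)(Br)Br
Why: The Appel reaction turns the primary allylic alcohol into the bromide by SN2 under neutral, cold conditions that should preserve the Z-alkene and the C–Si bond.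

Step 3
Reactants: 5 (Z)-(5-bromopent-3-en-1-yn-1-yl)trimethylsilane; 1 (Z)-pent-2-en-4-yn-1-ol
Product: 6 (2Z,7Z)-10-(trimethylsilyl)deca-2,7-diene-4,9-diyn-1-ol
Conditions: CuI (20 mol %), NaI (20 mol %), K2CO3 (1.5 equiv), DMF, 0 °C to rt, argon
Reagents that add atoms: none
Why: In this copper-catalysed acetylide allylation only 1 offers a terminal alkyne, because the alkyne of 5 is silyl-capped and the bromide cannot couple with itself, and SN2 attack at the primary carbon (which keeps the enyne conjugated) should form C5–C6 with both Z-alkenes retained.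

Step 4
Reactants: 6 (2Z,7Z)-10-(trimethylsilyl)deca-2,7-diene-4,9-diyn-1-ol
Product: 7 [(2R,3S)-3-[(4Z)-7-(trimethylsilyl)hept-4-ene-1,6-diyn-1-yl]oxiran-2-yl]methanol
Conditions: Ti(Oi-Pr)4 (15 mol %), D-(−)-diethyl tartrate (18 mol %), t-BuOOH (decane), 4 Å MS, CH2Cl2, −20 °C
Reagents that add atoms: tert-butyl hydroperoxide, CC(C)(C)OO
Why: Sharpless asymmetric epoxidation is hydroxyl-directed, so only the allylic C8=C9 alkene reacts, syn oxygen transfer to the Z-alkene makes the epoxide cis, and D-(−)-tartrate selects the face that gives 8S,9R.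

Step 5
Reactants: 7 [(2R,3S)-3-[(4Z)-7-(trimethylsilyl)hept-4-ene-1,6-diyn-1-yl]oxiran-2-yl]methanol
Product: 8 (2S,3S)-3-[(4Z)-7-(trimethylsilyl)hept-4-ene-1,6-diyn-1-yl]oxirane-2-carbaldehyde
Conditions: TEMPO (10 mol %), PhI(OAc)2 (1.1 equiv), CH2Cl2, rt
Reagents that add atoms: none
Why: Oxoammonium (TEMPO) oxidation of the primary alcohol stops at the aldehyde under base-free conditions, which should avoid epimerisation at C9 and leave the epoxide, alkenes and alkynes alone.

Step 6
Reactants: 9 propan-1-ol
Product: 10 propyl N,N-diisopropylcarbamate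
Conditions: i-Pr2NCOCl, Et3N, CH2Cl2, reflux
Reagents that add atoms: N,N-diisopropylcarbamoyl chloride, CC(C)N(C(C)C)C(=O)Cl
Why: Simple O-carbamoylation installs the group that directs the asymmetric lithiation and later serves as the leaving group.

Step 7
Reactants: 10 propyl N,N-diisopropylcarbamate; 11 4,4,5,5-tetramethyl-2-vinyl-1,3,2-dioxaborolane
Product: 14 (R)-4,4,5,5-tetramethyl-2-(pent-1-en-3-yl)-1,3,2-dioxaborolane, via lithiated carbamate 12 (not isolated), via vinyl boronate complex 13 (not isolated)
Conditions: s-BuLi, (−)-sparteine, Et2O, −78 °C; 11, −78 °C; MgBr2·OEt2, then reflux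
Reagents that add atoms: none
Why: In this lithiation–borylation s-BuLi/(−)-sparteine removes the pro-S alpha proton, 12 is borylated by 11 with retention, and the Matteson-type 1,2-metallate shift of the vinyl group in 13 expels the carbamate with inversion, which sets the R configuration of the alpha-ethyl allylboronate.

Step 8
Reactants: 14 (R)-4,4,5,5-tetramethyl-2-(pent-1-en-3-yl)-1,3,2-dioxaborolane; 8 (2S,3S)-3-[(4Z)-7-(trimethylsilyl)hept-4-ene-1,6-diyn-1-yl]oxirane-2-carbaldehyde
Product: 17 (3Z,8S,9R,10S,12E)-8,9-epoxy-1-(trimethylsilyl)pentadeca-3,12-diene-1,6-diyn-10-ol, via butyl boronate complex 15 (not isolated), via allyl borinic ester 16 (not isolated)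
Conditions: 14 (1.5 equiv), n-BuLi (1.4 equiv), THF, −78 °C; (CF3CO)2O, −78 °C; 8, −78 °C; then pH 7 buffer
Reagents that add atoms: none
Why: This allylboration runs through a closed chair (Zimmerman–Traxler type) in which the small borinic ester 16 places its alpha-ethyl group equatorial, so C10–C11 forms at the unsubstituted allyl terminus with a 12E-alkene, and the R boron-bearing centre is relayed to 10S (threo to the epoxide) under reagent control that should override the Felkin–Anh bias of the cis-epoxy aldehyde and turn any minor enantiomer of 8 into a separable diastereomer.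

Step 9
Reactants: 17 (3Z,8S,9R,10S,12E)-8,9-epoxy-1-(trimethylsilyl)pentadeca-3,12-diene-1,6-diyn-10-ol
Product: 18 (3Z,8S,9S,10S,12E)-10-(tert-butyldimethylsilyloxy)-8,9-epoxy-1-(trimethylsilyl)pentadeca-3,12-diene-1,6-diyne
Conditions: TBSCl, imidazole, DMAP (cat.), DMF, rt
Reagents that add atoms: tert-butyldimethylsilyl chloride, CC(C)(C)[Si](C)(C)Cl
Why: Standard imidazole-promoted O-silylation caps O10 so that it cannot compete as a nucleophile in step 10, without touching the epoxide or any stereocentre.

Step 10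
Reactants: 18 (3Z,8S,9S,10S,12E)-10-(tert-butyldimethylsilyloxy)-8,9-epoxy-1-(trimethylsilyl)pentadeca-3,12-diene-1,6-diyne
Product: 21 (3Z,8R,9R,10S,12R,13S)-8,13-dibromo-10-(tert-butyldimethylsilyloxy)-9,12-epoxy-1-(trimethylsilyl)pentadec-3-ene-1,6-diyne, via bromonium bromide 19 (not isolated), via bicyclic oxonium bromide 20 (not isolated)
Conditions: Br2 (1.0 equiv, dilute in CH2Cl2, syringe pump), 2,6-di-tert-butyl-4-methylpyridine (0.3 equiv), CH2Cl2/MeNO2 (5 mM), −60 °C, dark
Reagents that add atoms: bromine, BrBr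
Why: Br2 transfers Br+ reversibly to the C12=C13 alkene to give 19, the epoxide oxygen O9 attacks C12 from the rear to give the 1-oxoniabicyclo[3.1.0]hexane 20, and the bromide set loose in the first event opens 20 at C8 by SN2, so that O9–C12, C13–Br and C8–Br arise from one molecule of bromine. The closest known reaction type is halonium-induced participation of an epoxide in a gamma,delta-epoxy alkene (also known in transannular form) followed by halide capture of the epoxonium ion. Ring B closes in the 5-exo mode at the bromonium ion, which for a 1,2-dialkyl bromonium should beat 6-endo attack at C13. C12 and C13 are fixed relative to each other by anti addition of O9 and Br across the E-alkene and C8 by inversion at the cis-epoxide carbon, while C9 and C10 pass through unchanged. Which alkene face ends up in the product is decided at the ring closure (Curtin–Hammett situation): in 20 the C8 alkynyl group, endo because the epoxide is cis, and the C10 silyloxy group both lie on the concave face, so the CHBrEt chain should take the convex face and give the 2,5-trans ring with 12R,13S. The step needs attack on the dialkyl alkene rather than on the enyne or the alkynes (these are deactivated by their sp carbons), ring closure ahead of bromide collapse on 19 (high dilution, slow addition, polar medium) and opening at C8 rather than C9 (propargylic activation and an open exocyclic trajectory against a C9 that is shielded and inductively deactivated by C10–O and whose cleavage would cost the five-membered ring).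

Step 11
Reactants: 21 (3Z,8R,9R,10S,12R,13S)-8,13-dibromo-10-(tert-butyldimethylsilyloxy)-9,12-epoxy-1-(trimethylsilyl)pentadec-3-ene-1,6-diyne
Product: 22 (3Z,8R,9R,10S,12R,13S)-8,13-dibromo-9,12-epoxy-1-(trimethylsilyl)pentadec-3-ene-1,6-diyn-10-ol
Conditions: HF·pyridine, pyridine, THF, 0 °C to rt
Reagents that add atoms: none
Why: Acidic fluoride cleaves the O–Si bond of the secondary silyl ether, while the alkynyl C–Si bond, the propargylic and secondary bromides and all stereocentres should survive because no basic or strongly nucleophilic species is present.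

Step 12
Reactants: 22 (3Z,8R,9R,10S,12R,13S)-8,13-dibromo-9,12-epoxy-1-(trimethylsilyl)pentadec-3-ene-1,6-diyn-10-ol
Product: 23 (3Z,6Z,8S,9R,10S,12R,13S)-8,13-dibromo-7,10:9,12-diepoxy-1-(trimethylsilyl)pentadeca-3,6-dien-1-yne
Conditions: Ph3PAuNTf2 (5 mol %), 2,6-di-tert-butylpyridine (10 mol %), CH2Cl2, 0 °C; Et3N quench
Reagents that add atoms: none
Why: In this gold-catalysed intramolecular hydroalkoxylation the silver-free monovalent gold cation activates the C6–C7 alkyne, the cis-disposed C10 hydroxyl adds anti to C7 in the 5-exo-dig mode, and protodeauration with retention leaves C5 cis to O10, that is the 6Z enol ether of ring A, while the hindered base suppresses acid-induced double-bond migration.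

Step 13
Reactants: 23 (3Z,6Z,8S,9R,10S,12R,13S)-8,13-dibromo-7,10:9,12-diepoxy-1-(trimethylsilyl)pentadeca-3,6-dien-1-yne
Product: 24 (3Z,6Z,8S,9R,10S,12R,13S)-8,13-dibromo-7,10:9,12-diepoxypentadeca-3,6-dien-1-yne (target CNP0105780.1)
Conditions: n-Bu4NF (1.1 equiv), AcOH (1.1 equiv), THF, −20 °C
Reagents that add atoms: none
Why: Fluoride-induced protodesilylation of the alkynylsilane is very fast, and buffering with AcOH at low temperature should spare the allylic C8 bromide, the C13 bromide and the enol ether.

Compound list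
1 | (Z)-pent-2-en-4-yn-1-ol | C#C/C=C\CO | starting material
2 | chlorotrimethylsilane | C[Si](C)(C)Cl | starting material
3 | (Z)-trimethyl[5-(trimethylsilyloxy)pent-3-en-1-yn-1-yl]silane | C[Si](C)(C)C#C/C=C\CO[Si](C)(C)C | intermediate
4 | (Z)-5-(trimethylsilyl)pent-2-en-4-yn-1-ol | C[Si](C)(C)C#C/C=C\CO | intermediate
5 | (Z)-(5-bromopent-3-en-1-yn-1-yl)trimethylsilane | C[Si](C)(C)C#C/C=C\CBr | intermediate
6 | (2Z,7Z)-10-(trimethylsilyl)deca-2,7-diene-4,9-diyn-1-ol | C[Si](C)(C)C#C/C=C\CC#C/C=C\CO | intermediate
7 | [(2R,3S)-3-[(4Z)-7-(trimethylsilyl)hept-4-ene-1,6-diyn-1-yl]oxiran-2-yl]methanol | C[Si](C)(C)C#C/C=C\CC#C[C@@H]1O[C@@H]1CO | intermediate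
8 | (2S,3S)-3-[(4Z)-7-(trimethylsilyl)hept-4-ene-1,6-diyn-1-yl]oxirane-2-carbaldehyde | C[Si](C)(C)C#C/C=C\CC#C[C@@H]1O[C@@H]1C=O | intermediate
9 | propan-1-ol | CCCO | starting material
10 | propyl N,N-diisopropylcarbamate | CCCOC(=O)N(C(C)C)C(C)C | intermediate
11 | 4,4,5,5-tetramethyl-2-vinyl-1,3,2-dioxaborolane | C=CB1OC(C)(C)C(C)(C)O1 | starting material
12 | (S)-1-lithiopropyl N,N-diisopropylcarbamate (as its sparteine complex) | [Li][C@@H](CC)OC(=O)N(C(C)C)C(C)C | intermediate
13 | lithium boronate complex of 11 bearing the (S)-1-(carbamoyloxy)propyl group on boron | [Li+].C=C[B-]1(OC(C)(C)C(C)(C)O1)[C@@H](CC)OC(=O)N(C(C)C)C(C)C | intermediate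
14 | (R)-4,4,5,5-tetramethyl-2-(pent-1-en-3-yl)-1,3,2-dioxaborolane | C=C[C@@H](CC)B1OC(C)(C)C(C)(C)O1 | intermediate
15 | lithium B-butyl boronate complex of 14 | [Li+].C=C[C@@H](CC)[B-]1(CCCC)OC(C)(C)C(C)(C)O1 | intermediate
16 | butyl[(R)-pent-1-en-3-yl]borinic acid 2,3-dimethyl-3-(trifluoroacetoxy)butan-2-yl ester | C=C[C@@H](CC)B(CCCC)OC(C)(C)C(C)(C)OC(=O)C(F)(F)F | intermediate
17 | (3Z,8S,9R,10S,12E)-8,9-epoxy-1-(trimethylsilyl)pentadeca-3,12-diene-1,6-diyn-10-ol (cis-epoxide, C10–OH threo to it) | C[Si](C)(C)C#C/C=C\CC#C[C@@H]1O[C@@H]1[C@@H](O)C/C=C/CC | intermediate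
18 | (3Z,8S,9S,10S,12E)-10-(tert-butyldimethylsilyloxy)-8,9-epoxy-1-(trimethylsilyl)pentadeca-3,12-diene-1,6-diyne | C[Si](C)(C)C#C/C=C\CC#C[C@@H]1O[C@@H]1[C@@H](O[Si](C)(C)C(C)(C)C)C/C=C/CC | intermediate
19 | C12–C13 bromonium bromide of 18 (trans-disubstituted bromiranium ring) | C[Si](C)(C)C#C/C=C\CC#C[C@@H]1O[C@@H]1[C@@H](O[Si](C)(C)C(C)(C)C)C[C@@H]2[Br+][C@H]2CC.[Br-] | intermediate
20 | 1-oxoniabicyclo[3.1.0]hexane bromide with O9 bonded to C8, C9 and C12 and C13–Br in place | C[Si](C)(C)C#C/C=C\CC#C[C@H]1[C@H]2[C@@H](O[Si](C)(C)C(C)(C)C)C[C@H]([C@@H](Br)CC)[O+]12.[Br-] | intermediate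
21 | (3Z,8R,9R,10S,12R,13S)-8,13-dibromo-10-(tert-butyldimethylsilyloxy)-9,12-epoxy-1-(trimethylsilyl)pentadec-3-ene-1,6-diyne | C[Si](C)(C)C#C/C=C\CC#C[C@@H](Br)[C@@H]1O[C@@H]([C@@H](Br)CC)C[C@@H]1O[Si](C)(C)C(C)(C)C | intermediate
22 | (3Z,8R,9R,10S,12R,13S)-8,13-dibromo-9,12-epoxy-1-(trimethylsilyl)pentadec-3-ene-1,6-diyn-10-ol | C[Si](C)(C)C#C/C=C\CC#C[C@@H](Br)[C@@H]1O[C@@H]([C@@H](Br)CC)C[C@@H]1O | intermediate
23 | (3Z,6Z,8S,9R,10S,12R,13S)-8,13-dibromo-7,10:9,12-diepoxy-1-(trimethylsilyl)pentadeca-3,6-dien-1-yne | C[Si](C)(C)C#C/C=C\C/C=C1\O[C@H]2C[C@H]([C@@H](Br)CC)O[C@H]2[C@@H]1Br | intermediate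
24 | (3Z,6Z,8S,9R,10S,12R,13S)-8,13-dibromo-7,10:9,12-diepoxypentadeca-3,6-dien-1-yne | C#C/C=C\C/C=C1\O[C@H]2C[C@H]([C@@H](Br)CC)O[C@H]2[C@@H]1Br | target

Total step count: 13. Longest linear sequence: 11 steps (steps 1–5 and 8–13, from 1); steps 6 and 7 form a two-step side branch.

Steps most likely to fail

1. Step 10.
- What may go wrong: bromide may collapse onto the bromonium ion before O9 engages (plain 1,2-dibromination). The two alkene faces may be poorly differentiated. The epoxonium ion may be opened in the SN2' sense or at C9.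
- Fallback (from 18, back at 21): the two C–Br bonds are made in separate, individually known operations and in the reverse order. LiBr and AcOH in THF should open the epoxide by SN2 at the propargylic carbon C8 to give the (8R,9R,10S)-configured bromohydrin F1. N-Bromosuccinimide in MeCN at −20 °C should then effect 5-exo bromoetherification of the free C9 hydroxyl onto the 12E-alkene and deliver 21.

2. Step 12.
- What may go wrong: the inductive pull of the propargylic bromide may divert the hydroxyl to C6 (6-endo closure). Traces of acid may move the enol ether double bond into the ring. The cationic catalyst may ionise the propargylic C–Br bond.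
- Fallback (from 22, back at 23): stoichiometric oxymetallation under basic conditions replaces catalytic pi-acid activation. Hg(OCOCF3)2 and Et3N in CH2Cl2 at −78 °C, followed by a NaCl wash, should give by anti 5-exo addition the isolable (6E)-6-chloromercurio enol ether F2. Protodemercuration with retention by pyridinium chloride in CH2Cl2 at −40 °C should then give 23.

3. Step 8.
- What may go wrong: reagent and substrate preferences are mismatched, so facial selectivity at C10 and E selectivity at C12=C13 may erode together. The sensitive epoxy aldehyde may also decompose before it is consumed.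
- Fallback (from 8, back at 17): substrate control followed by inversion. (E)-Pent-2-enylbarium chloride, made from (E)-1-chloropent-2-ene and activated barium metal (BaI2, lithium biphenylide) in THF at −78 °C, reacts at its alpha carbon with retention of alkene geometry and should give mainly the Felkin–Anh product, the 10R alcohol F3. A Mitsunobu reaction (4-nitrobenzoic acid, PPh3, diisopropyl azodicarboxylate, toluene, 0 °C) inverts C10 to the 10S 4-nitrobenzoate F4. i-Bu2AlH in CH2Cl2 at −78 °C then removes the ester without touching the alkynylsilane and gives 17.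

Further compounds
F1 | step 10 | (3Z,8R,9R,10S,12E)-8-bromo-10-(tert-butyldimethylsilyloxy)-1-(trimethylsilyl)pentadeca-3,12-diene-1,6-diyn-9-ol | C[Si](C)(C)C#C/C=C\CC#C[C@@H](Br)[C@H](O)[C@@H](O[Si](C)(C)C(C)(C)C)C/C=C/CC
F2 | step 12 | (3Z,6E,8S,9R,10S,12R,13S)-8,13-dibromo-6-(chloromercurio)-7,10:9,12-diepoxy-1-(trimethylsilyl)pentadeca-3,6-dien-1-yne | C[Si](C)(C)C#C/C=C\C/C([Hg]Cl)=C1\O[C@H]2C[C@H]([C@@H](Br)CC)O[C@H]2[C@@H]1Br
F3 | step 8 | (3Z,8S,9R,10R,12E)-8,9-epoxy-1-(trimethylsilyl)pentadeca-3,12-diene-1,6-diyn-10-ol | C[Si](C)(C)C#C/C=C\CC#C[C@@H]1O[C@@H]1[C@H](O)C/C=C/CC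
F4 | step 8 | (3Z,8S,9R,10S,12E)-8,9-epoxy-1-(trimethylsilyl)pentadeca-3,12-diene-1,6-diyn-10-yl 4-nitrobenzoate | C[Si](C)(C)C#C/C=C\CC#C[C@@H]1O[C@@H]1[C@@H](OC(=O)c2ccc(cc2)[N+](=O)[O-])C/C=C/CC
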